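**Retrosynthetic overview**
1. Target 27 ← isocupressic acid 26 (O-acetylation) ← ester 24. The C4 quaternary centre of 24 comes from α-face methylation of the C19 ester enolate of trans-decalin 23, after reductive removal of a temporary C1 carbonyl (21 → 23).
2. Key disconnection: ring A (C1–C2–C3–C4–C5–C10) is cut 3 + 3 into a C2–C1(=O)–C10 methyl ketone (donor at C10, then C2) and a C5=C4(CO2Me)–C3H2–OMe unit (acceptor at C5, then C3). C5–C10 is also the bond that closes ring B, so acyclic 19 should give both rings in one Michael/elimination/Michael cascade.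
3. Enabling feature: in ring A the carboxyl carbon C19 sits on C4 between C3 and C5, and C1 sits between C10 and C2. A carbonyl parked on C1 plus the ester on C4 make the two three-carbon halves of ring A a 1,3-bis-nucleophile and a 1,3-bis-electrophile, and C5/C10 are the fusion atoms shared with ring B.
4. Stereochemistry: C9 is the only fixed centre of 19 (Rh-catalysed conjugate alkenylation) and relays to C10 and C5. The C10 epimers and C4=C5 isomers of 19 converge, and C4 is set last.
5. Ring order: ring B (C5–C10), then ring A (C2–C3), same flask. Carbon sources: geraniol (C9, C11–C16), phosphonate 6 (C1, C10), trifluoroborate 13 (C5–C8, C17), acrylate 18 (C3, C4, C19), MeMgBr (C2), MeI (C20, C18).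

Key step: step 12

Remark: atoms are referred to by labdane numbering (C1–C20). Centres that become planar in a later step (C10 before step 12, C4 before step 14) are carried as epimer mixtures.
Assumption: 2-bromohexa-1,5-diene and methyl 2-(methoxymethyl)prop-2-enoate are made (steps 5, 6 and 10) rather than bought; all other starting materials are stock items.

**Step 1**
Reactants: 1 geraniol
Product: 2 geranyl tert-butyldiphenylsilyl ether
Conditions: TBDPSCl, imidazole, DMF, 0 °C → rt
Reagents that add atoms: tert-butyl(chloro)diphenylsilane, CC(C)(C)[Si](Cl)(c1ccccc1)c1ccccc1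
Why: Imidazole-promoted silylation of the primary allylic alcohol gives an ether that should survive bases and organometallics and is removed by fluoride in step 15; no stereocentre is formed.

**Step 2**
Reactants: 2 geranyl tert-butyldiphenylsilyl ether
Product: 3 6,7-epoxygeranyl tert-butyldiphenylsilyl ether (racemic epoxide)
Conditions: mCPBA, NaHCO3, CH2Cl2, −20 °C → 0 °C
Reagents that add atoms: 3-chloroperoxybenzoic acid, OOC(=O)c1cccc(Cl)c1
Why: Prilezhaev epoxidation is expected to select the remote, more electron-rich 6,7-alkene over the 2,3-alkene, which is deactivated by the allylic oxygen and shielded by the silyl group; the racemic epoxide carbons are excised in step 3.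

**Step 3**
Reactants: 3 6,7-epoxygeranyl tert-butyldiphenylsilyl ether
Product: 5 (4E)-6-[(tert-butyldiphenylsilyl)oxy]-4-methylhex-4-enal, via vicinal diol 4 (not isolated)
Conditions: H5IO6, THF/H2O, 0 °C → rt
Reagents that add atoms: none
Why: Periodic acid opens the epoxide to diol 4 and cleaves it in the same flask (Malaprade glycol cleavage), releasing acetone and the aldehyde whose carbonyl carbon becomes C9.

**Step 4**
Reactants: 5 (4E)-6-[(tert-butyldiphenylsilyl)oxy]-4-methylhex-4-enal; 6 diethyl {2-[methoxy(methyl)amino]-2-oxoethyl}phosphonate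
Product: 7 (2E,6E)-8-[(tert-butyldiphenylsilyl)oxy]-N-methoxy-N,6-dimethylocta-2,6-dienamide
Conditions: NaH, THF, 0 °C → rt
Reagents that add atoms: none
Why: Horner–Wadsworth–Emmons olefination with the stabilised Weinreb phosphonate gives the E-enamide and brings in C10 and C1 at the acyl oxidation level needed for steps 8 and 9.

**Step 5**
Reactants: 8 allylmagnesium bromide; 9 2,3-dibromoprop-1-ene
Product: 10 2-bromohexa-1,5-diene
Conditions: Et2O, 0 °C → rt
Reagents that add atoms: none
Why: Allylic substitution of the reactive allylic bromide by the allyl Grignard reagent leaves the vinylic bromide untouched and gives the C5–C8/C17 unit.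

**Step 6**
Reactants: 10 2-bromohexa-1,5-diene
Product: 13 potassium trifluoro(hexa-1,5-dien-2-yl)borate, via hexa-1,5-dien-2-ylmagnesium bromide 11 (not isolated), via dimethyl hexa-1,5-dien-2-ylboronate 12 (not isolated)
Conditions: Mg, THF, reflux; B(OMe)3, −78 °C → rt; aq. KHF2, rt
Reagents that add atoms: trimethyl borate, COB(OC)OC; potassium hydrogen difluoride, F.[F-].[K+]
Why: Magnesium insertion into the vinylic bromide, borylation of Grignard 11 and fluorination of boronate 12 with KHF2 should give the air-stable alkenyltrifluoroborate.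

**Step 7**
Reactants: 7 (2E,6E)-8-[(tert-butyldiphenylsilyl)oxy]-N-methoxy-N,6-dimethylocta-2,6-dienamide; 13 potassium trifluoro(hexa-1,5-dien-2-yl)borate
Product: 14 (3R,6E)-8-[(tert-butyldiphenylsilyl)oxy]-3-(hexa-1,5-dien-2-yl)-N-methoxy-N,6-dimethyloct-6-enamide
Conditions: [Rh(cod)2]BF4 (3 mol %), (S)-BINAP (3.3 mol %), toluene/H2O 10:1, 100 °C
Reagents that add atoms: none
Why: Rh-catalysed asymmetric conjugate addition (Hayashi–Miyaura reaction) of the alkenylboron reagent to the E-enamide creates C9, the alkenyl group being delivered to the face that is Si at C2 and Re at C3, as predicted for (S)-BINAP by the model established for enones and E-configured unsaturated amides, which corresponds to 3R.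

**Step 8**
Reactants: 14 (3R,6E)-8-[(tert-butyldiphenylsilyl)oxy]-3-(hexa-1,5-dien-2-yl)-N-methoxy-N,6-dimethyloct-6-enamide
Product: 15 (3R,6E)-8-[(tert-butyldiphenylsilyl)oxy]-3-(hexa-1,5-dien-2-yl)-N-methoxy-N,2,6-trimethyloct-6-enamide (both C2 epimers)
Conditions: LiN(i-Pr)2, THF, −78 °C; MeI, −78 → −20 °C
Reagents that add atoms: iodomethane, CI
Why: Alkylation of the amide lithium enolate places C20 on C10, the only enolisable position, which avoids the regiochemistry problem of methylating a methyl ketone; the new centre is formed as an epimer mixture because it becomes planar again in step 12.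

**Step 9**
Reactants: 15 (3R,6E)-8-[(tert-butyldiphenylsilyl)oxy]-3-(hexa-1,5-dien-2-yl)-N-methoxy-N,2,6-trimethyloct-6-enamide
Product: 16 (4R,7E)-9-[(tert-butyldiphenylsilyl)oxy]-4-(hexa-1,5-dien-2-yl)-3,7-dimethylnon-7-en-2-one (both C3 epimers)
Conditions: MeMgBr, THF, 0 °C → rt; aq. NH4Cl
Reagents that add atoms: methylmagnesium bromide, C[Mg]Br
Why: Weinreb ketone synthesis: the chelated tetrahedral adduct prevents over-addition and delivers C2 as the acetyl methyl group.

**Step 10**
Reactants: 17 methyl 2-(bromomethyl)prop-2-enoate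
Product: 18 methyl 2-(methoxymethyl)prop-2-enoate
Conditions: NaOMe, MeOH, 0 °C
Reagents that add atoms: sodium methoxide, [Na+].[O-]C
Why: Methoxide displaces the allylic bromide (the SN2 and SN2′ paths give the same product), installing the latent leaving group on C3.

**Step 11**
Reactants: 16 (4R,7E)-9-[(tert-butyldiphenylsilyl)oxy]-4-(hexa-1,5-dien-2-yl)-3,7-dimethylnon-7-en-2-one; 18 methyl 2-(methoxymethyl)prop-2-enoate
Product: 19 methyl (7R,10E)-12-[(tert-butyldiphenylsilyl)oxy]-2-(methoxymethyl)-10-methyl-6-methylidene-7-(3-oxobutan-2-yl)dodeca-2,10-dienoate (2E/2Z mixture; both epimers at the oxobutyl carbon)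
Conditions: 18 (4 equiv), second-generation Hoveyda–Grubbs catalyst (5 mol %), CH2Cl2, 40 °C
Reagents that add atoms: none
Why: Olefin cross-metathesis should engage only the monosubstituted alkene of 16 (the 1,1-disubstituted and trisubstituted alkenes are too hindered) with an excess of the non-dimerising 2-substituted acrylate, and either geometry of the new enoate is usable because C5 becomes sp3 in step 12.

**Step 12**
Reactants: 19 methyl (7R,10E)-12-[(tert-butyldiphenylsilyl)oxy]-2-(methoxymethyl)-10-methyl-6-methylidene-7-(3-oxobutan-2-yl)dodeca-2,10-dienoate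
Product: 21 methyl (4aS,5S,8aS)-5-{(3E)-5-[(tert-butyldiphenylsilyl)oxy]-3-methylpent-3-en-1-yl}-4a-methyl-6-methylidene-4-oxodecahydronaphthalene-1-carboxylate (trans-fused; both C1 epimers), via monocyclic acrylate 20 (not isolated)
Conditions: KOt-Bu (1.05 equiv), THF (0.01 M), −40 °C → rt; then AcOH
Reagents that add atoms: none
Why: Proposed new method: one equivalent of KOt-Bu converts the ketone into its equilibrating potassium enolates; only the C10 enolate has a six-membered option, a Michael addition to C5 of the 2-(methoxymethyl)enoate, after which the C4 ester enolate expels methoxide (E1cB) to give acrylate 20, and the alkoxide so released enolises the acetyl methyl (C2), which adds to C3 of the new acrylate before the C4 enolate is protonated. The closest known reaction type is the α,α′-annulation of ketone enolates and enamines with 2-(halomethyl)- or 2-(acyloxymethyl)acrylates (Michael addition/elimination followed by a second Michael addition), known intermolecularly for bridged bicycles and here run within one chain so that the first bond is also a ring bond. Ring B closes in the 6-(enolexo)-exo-trig mode through a chair and ring A in the 6-(enolendo)-endo-trig mode. C10 and C5 are controlled by the C9 stereocentre: with the side chain equatorial, allylic 1,3-strain makes C9–H eclipse the enolate C10=C1 bond, so that C1 ends equatorial and the C10 methyl axial and anti to C9–H, and C4 takes the equatorial site on C5; this trans-diequatorial C1/C4 pair can only close to the trans-decalin, while C4 itself stays an epimer mixture until step 14. The step needs C10-over-C2 regioselectivity, secured by ring size (the C2 enolate could only close eight- or ten-membered rings, and high dilution suppresses its intermolecular reactions), and Michael addition in preference to 1,4-elimination of methanol through γ-deprotonation at C6, secured by the single equivalent of base being held by the more acidic ketone and by a poor nucleofuge that departs only from the ester enolate formed after the C–C bond. Both C10 epimers and both alkene isomers of 19 pass through the same planar enolate and the same chair, so the four-component mixture should converge on one ring system.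

**Step 13**
Reactants: 21 methyl (4aS,5S,8aS)-5-{(3E)-5-[(tert-butyldiphenylsilyl)oxy]-3-methylpent-3-en-1-yl}-4a-methyl-6-methylidene-4-oxodecahydronaphthalene-1-carboxylate
Product: 23 methyl (4aS,5S,8aS)-5-{(3E)-5-[(tert-butyldiphenylsilyl)oxy]-3-methylpent-3-en-1-yl}-4a-methyl-6-methylidenedecahydronaphthalene-1-carboxylate (both C1 epimers), via tosylhydrazone 22 (not isolated)
Conditions: TsNHNH2, EtOH, 70 °C; catecholborane, CHCl3, 0 °C; NaOAc·3H2O, 60 °C
Reagents that add atoms: none
Why: Tosylhydrazone reduction of the Caglioti type with catecholborane: hydride adds to the C=N bond of 22 at 0 °C and acetate then triggers loss of sulfinate and N2, turning C1 into CH2 without touching the ester, the silyl ether or the alkenes.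

**Step 14**
Reactants: 23 methyl (4aS,5S,8aS)-5-{(3E)-5-[(tert-butyldiphenylsilyl)oxy]-3-methylpent-3-en-1-yl}-4a-methyl-6-methylidenedecahydronaphthalene-1-carboxylate
Product: 24 methyl (1S,4aR,5S,8aR)-5-{(3E)-5-[(tert-butyldiphenylsilyl)oxy]-3-methylpent-3-en-1-yl}-1,4a-dimethyl-6-methylidenedecahydronaphthalene-1-carboxylate
Conditions: LiN(i-Pr)2, THF, −78 → 0 °C; MeI, −78 °C → rt
Reagents that add atoms: iodomethane, CI
Why: Ester enolate alkylation: MeI approaches the exocyclic C4 enolate from the α face, away from the syn-axial C10 methyl, so the new methyl (C18) is equatorial and the ester (C19) axial, the known preference of C4 ester enolates in 10-methyl trans-decalins, which should set C4 as S from either epimer of 23.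

**Step 15**
Reactants: 24 methyl (1S,4aR,5S,8aR)-5-{(3E)-5-[(tert-butyldiphenylsilyl)oxy]-3-methylpent-3-en-1-yl}-1,4a-dimethyl-6-methylidenedecahydronaphthalene-1-carboxylate
Product: 25 methyl isocupressate
Conditions: Bu4NF, THF, rt
Reagents that add atoms: none
Why: Fluoride-induced Si–O cleavage of the silyl ether frees the C15 alcohol, and the hindered methyl ester is inert.

**Step 16**
Reactants: 25 methyl isocupressate
Product: 26 isocupressic acid
Conditions: NaSEt, DMF, 90 °C; aq. HCl work-up
Reagents that add atoms: none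
Why: SN2 demethylation by thiolate attacks the ester methyl carbon and not the shielded axial carbonyl, the standard way to open hindered C19 methyl esters, and the alkenes and the alcohol are not affected.

**Step 17**
Reactants: 26 isocupressic acid
Product: 27 15-acetoxyisocupressic acid
Conditions: Ac2O, pyridine, DMAP (cat.), CH2Cl2, 0 °C → rt; aq. NaHCO3, then dilute acid
Reagents that add atoms: acetic anhydride, CC(=O)OC(C)=O
Why: DMAP-catalysed acylation of the primary allylic alcohol; the hindered tertiary acid can at most form a mixed anhydride, which the aqueous work-up hydrolyses back to the acid.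

**Compound list**
1 | geraniol, (2E)-3,7-dimethylocta-2,6-dien-1-ol | CC(C)=CCC/C(C)=C/CO | starting material
2 | geranyl tert-butyldiphenylsilyl ether | CC(C)=CCC/C(C)=C/CO[Si](c1ccccc1)(c1ccccc1)C(C)(C)C | intermediate
3 | 6,7-epoxygeranyl tert-butyldiphenylsilyl ether (racemic epoxide) | CC1(C)OC1CC/C(C)=C/CO[Si](c1ccccc1)(c1ccccc1)C(C)(C)C | intermediate
4 | vicinal diol, (6E)-8-[(tert-butyldiphenylsilyl)oxy]-2,6-dimethyloct-6-ene-2,3-diol | CC(C)(O)C(O)CC/C(C)=C/CO[Si](c1ccccc1)(c1ccccc1)C(C)(C)C | intermediate
5 | (4E)-6-[(tert-butyldiphenylsilyl)oxy]-4-methylhex-4-enal | O=CCC/C(C)=C/CO[Si](c1ccccc1)(c1ccccc1)C(C)(C)C | intermediate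
6 | diethyl {2-[methoxy(methyl)amino]-2-oxoethyl}phosphonate | CCOP(=O)(CC(=O)N(C)OC)OCC | starting material
7 | (2E,6E)-8-[(tert-butyldiphenylsilyl)oxy]-N-methoxy-N,6-dimethylocta-2,6-dienamide | CON(C)C(=O)/C=C/CC/C(C)=C/CO[Si](c1ccccc1)(c1ccccc1)C(C)(C)C | intermediate
8 | allylmagnesium bromide | C=CC[Mg]Br | starting material
9 | 2,3-dibromoprop-1-ene | C=C(Br)CBr | starting material
10 | 2-bromohexa-1,5-diene | C=CCCC(Br)=C | intermediate
11 | hexa-1,5-dien-2-ylmagnesium bromide | C=CCCC(=C)[Mg]Br | intermediate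
12 | dimethyl hexa-1,5-dien-2-ylboronate | C=CCCC(=C)B(OC)OC | intermediate
13 | potassium trifluoro(hexa-1,5-dien-2-yl)borate | [K+].C=CCCC(=C)[B-](F)(F)F | intermediate
14 | (3R,6E)-8-[(tert-butyldiphenylsilyl)oxy]-3-(hexa-1,5-dien-2-yl)-N-methoxy-N,6-dimethyloct-6-enamide | CON(C)C(=O)C[C@H](C(=C)CCC=C)CC/C(C)=C/CO[Si](c1ccccc1)(c1ccccc1)C(C)(C)C | intermediate
15 | (3R,6E)-8-[(tert-butyldiphenylsilyl)oxy]-3-(hexa-1,5-dien-2-yl)-N-methoxy-N,2,6-trimethyloct-6-enamide (both C2 epimers) | CON(C)C(=O)C(C)[C@H](C(=C)CCC=C)CC/C(C)=C/CO[Si](c1ccccc1)(c1ccccc1)C(C)(C)C | intermediate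
16 | (4R,7E)-9-[(tert-butyldiphenylsilyl)oxy]-4-(hexa-1,5-dien-2-yl)-3,7-dimethylnon-7-en-2-one (both C3 epimers) | CC(=O)C(C)[C@H](C(=C)CCC=C)CC/C(C)=C/CO[Si](c1ccccc1)(c1ccccc1)C(C)(C)C | intermediate
17 | methyl 2-(bromomethyl)prop-2-enoate | C=C(CBr)C(=O)OC | starting material
18 | methyl 2-(methoxymethyl)prop-2-enoate | C=C(COC)C(=O)OC | intermediate
19 | methyl (7R,10E)-12-[(tert-butyldiphenylsilyl)oxy]-2-(methoxymethyl)-10-methyl-6-methylidene-7-(3-oxobutan-2-yl)dodeca-2,10-dienoate (2E/2Z; both epimers at the oxobutyl carbon) | CC(=O)C(C)[C@H](C(=C)CCC=C(COC)C(=O)OC)CC/C(C)=C/CO[Si](c1ccccc1)(c1ccccc1)C(C)(C)C | intermediate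
20 | monocyclic acrylate, methyl 2-[(1R,2R,3S)-2-acetyl-3-{(3E)-5-[(tert-butyldiphenylsilyl)oxy]-3-methylpent-3-en-1-yl}-2-methyl-4-methylidenecyclohexyl]prop-2-enoate | C=C1CC[C@@H](C(=C)C(=O)OC)[C@](C)(C(C)=O)[C@H]1CC/C(C)=C/CO[Si](c1ccccc1)(c1ccccc1)C(C)(C)C | intermediate
21 | methyl (4aS,5S,8aS)-5-{(3E)-5-[(tert-butyldiphenylsilyl)oxy]-3-methylpent-3-en-1-yl}-4a-methyl-6-methylidene-4-oxodecahydronaphthalene-1-carboxylate (trans-fused; both C1 epimers) | C=C1CC[C@@H]2[C@](C)(C(=O)CCC2C(=O)OC)[C@H]1CC/C(C)=C/CO[Si](c1ccccc1)(c1ccccc1)C(C)(C)C | intermediate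
22 | tosylhydrazone of 21 at C4 of the decalin (labdane C1) | C=C1CC[C@@H]2[C@](C)(C(=NNS(=O)(=O)c3ccc(C)cc3)CCC2C(=O)OC)[C@H]1CC/C(C)=C/CO[Si](c1ccccc1)(c1ccccc1)C(C)(C)C | intermediate
23 | methyl (4aS,5S,8aS)-5-{(3E)-5-[(tert-butyldiphenylsilyl)oxy]-3-methylpent-3-en-1-yl}-4a-methyl-6-methylidenedecahydronaphthalene-1-carboxylate (both C1 epimers) | C=C1CC[C@@H]2[C@](C)(CCCC2C(=O)OC)[C@H]1CC/C(C)=C/CO[Si](c1ccccc1)(c1ccccc1)C(C)(C)C | intermediate
24 | methyl (1S,4aR,5S,8aR)-5-{(3E)-5-[(tert-butyldiphenylsilyl)oxy]-3-methylpent-3-en-1-yl}-1,4a-dimethyl-6-methylidenedecahydronaphthalene-1-carboxylate | C=C1CC[C@@H]2[C@](C)(CCC[C@]2(C)C(=O)OC)[C@H]1CC/C(C)=C/CO[Si](c1ccccc1)(c1ccccc1)C(C)(C)C | intermediate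
25 | methyl isocupressate, methyl (1S,4aR,5S,8aR)-5-[(3E)-5-hydroxy-3-methylpent-3-en-1-yl]-1,4a-dimethyl-6-methylidenedecahydronaphthalene-1-carboxylate | C=C1CC[C@@H]2[C@](C)(CCC[C@]2(C)C(=O)OC)[C@H]1CC/C(C)=C/CO | intermediate
26 | isocupressic acid, (1S,4aR,5S,8aR)-5-[(3E)-5-hydroxy-3-methylpent-3-en-1-yl]-1,4a-dimethyl-6-methylidenedecahydronaphthalene-1-carboxylic acid | C=C1CC[C@@H]2[C@](C)(CCC[C@]2(C)C(=O)O)[C@H]1CC/C(C)=C/CO | intermediate
27 | 15-acetoxyisocupressic acid, (1S,4aR,5S,8aR)-5-[(3E)-5-acetoxy-3-methylpent-3-en-1-yl]-1,4a-dimethyl-6-methylidenedecahydronaphthalene-1-carboxylic acid | C=C1CC[C@@H]2[C@](C)(CCC[C@]2(C)C(=O)O)[C@H]1CC/C(C)=C/COC(C)=O | target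

**Step count**
Total: 17 steps. Longest linear sequence: 14 steps (1–4, 7–9, 11–17, from geraniol).

**Steps most likely to fail**

Step 12 (proposed new method). The first ring closure may lose out to 1,4-elimination of methanol from the γ-deprotonated enoate or to intermolecular reactions of the C2 enolate, or the C5–C10 bond may form through the diastereomeric chair and lead into the cis-fused series. The fallback uses known reactions only; it sets out from 16 and comes back at 21. Cross-metathesis of 16 with methyl acrylate (second-generation Hoveyda–Grubbs catalyst, CH2Cl2, 40 °C) should give the simple keto enoate F1. A base-mediated 6-exo intramolecular Michael addition of the ketone (KOt-Bu, THF/t-BuOH, −20 °C) should then close ring B to the acetyl cyclohexylacetate F2. Heating F2 with N,N-dimethylformamide dimethyl acetal converts the methyl ketone into the enaminone F3. KN(SiMe3)2 (THF, −78 °C → rt, then AcOH) forms the ester enolate of F3, which adds to the enaminone carbon and loses dimethylamine to give the ring A enone F4. Conjugate reduction of F4 with Stryker's reagent [(Ph3P)CuH]6 (benzene, rt) then gives 21.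

Step 7. Turnover may be poor because the 1,1-disubstituted alkenylboron reagent protodeboronates faster than it adds to the sluggish Weinreb enamide, or the facial selectivity may be insufficient or of the wrong sense. The fallback replaces catalyst control by a chelated oxazolidinone auxiliary; it sets out from 5 (with bromide 10 as the alkenyl source) and comes back at 14. Wittig olefination of 5 with ethyl (triphenylphosphoranylidene)acetate gives the E-enoate F5, and LiOH hydrolysis gives the acid F6. Activation with pivaloyl chloride/Et3N and acylation of lithiated (4S)-4-phenyl-1,3-oxazolidin-2-one gives the N-enoyl imide F7. The organocopper reagent from Grignard 11 and CuBr·SMe2 (THF, −78 → −20 °C) should add anti to the phenyl group of the magnesium-chelated imide to give the 3R adduct F8. Me3Al/MeNHOMe·HCl then converts F8 into Weinreb amide 14 and releases the auxiliary.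

Step 13. Condensation of the hydrazide with the C1 carbonyl, which is flanked by the quaternary C10 and crowded by the C9 side chain, may be incomplete, or the hydrazone may eliminate and not be reduced. The fallback is a radical deoxygenation; it sets out from 21 and comes back at 23. NaBH4 (MeOH, 0 °C) reduces the ketone to the C1 alcohol F9. NaH, CS2 and MeI (THF, 0 °C → rt) convert F9 into the S-methyl xanthate F10. Barton–McCombie reduction of F10 (Bu3SnH, AIBN, toluene, 110 °C) gives 23.

**Further compounds**
F1 | step 12 | methyl (2E,7R,10E)-12-[(tert-butyldiphenylsilyl)oxy]-10-methyl-6-methylidene-7-(3-oxobutan-2-yl)dodeca-2,10-dienoate | CC(=O)C(C)[C@H](C(=C)CC/C=C/C(=O)OC)CC/C(C)=C/CO[Si](c1ccccc1)(c1ccccc1)C(C)(C)C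
F2 | step 12 | methyl 2-[(1S,2S,3S)-2-acetyl-3-{(3E)-5-[(tert-butyldiphenylsilyl)oxy]-3-methylpent-3-en-1-yl}-2-methyl-4-methylidenecyclohexyl]acetate | C=C1CC[C@@H](CC(=O)OC)[C@](C)(C(C)=O)[C@H]1CC/C(C)=C/CO[Si](c1ccccc1)(c1ccccc1)C(C)(C)C
F3 | step 12 | methyl 2-[(1S,2S,3S)-3-{(3E)-5-[(tert-butyldiphenylsilyl)oxy]-3-methylpent-3-en-1-yl}-2-[(2E)-3-(dimethylamino)prop-2-enoyl]-2-methyl-4-methylidenecyclohexyl]acetate | C=C1CC[C@@H](CC(=O)OC)[C@](C)(C(=O)/C=C/N(C)C)[C@H]1CC/C(C)=C/CO[Si](c1ccccc1)(c1ccccc1)C(C)(C)C
F4 | step 12 | methyl (4aS,5S,8aS)-5-{(3E)-5-[(tert-butyldiphenylsilyl)oxy]-3-methylpent-3-en-1-yl}-4a-methyl-6-methylidene-4-oxo-1,4,4a,5,6,7,8,8a-octahydronaphthalene-1-carboxylate (both C1 epimers) | C=C1CC[C@@H]2[C@](C)(C(=O)C=CC2C(=O)OC)[C@H]1CC/C(C)=C/CO[Si](c1ccccc1)(c1ccccc1)C(C)(C)C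
F5 | step 7 | ethyl (2E,6E)-8-[(tert-butyldiphenylsilyl)oxy]-6-methylocta-2,6-dienoate | CCOC(=O)/C=C/CC/C(C)=C/CO[Si](c1ccccc1)(c1ccccc1)C(C)(C)C
F6 | step 7 | (2E,6E)-8-[(tert-butyldiphenylsilyl)oxy]-6-methylocta-2,6-dienoic acid | OC(=O)/C=C/CC/C(C)=C/CO[Si](c1ccccc1)(c1ccccc1)C(C)(C)C
F7 | step 7 | (4S)-3-{(2E,6E)-8-[(tert-butyldiphenylsilyl)oxy]-6-methylocta-2,6-dienoyl}-4-phenyl-1,3-oxazolidin-2-one | O=C(/C=C/CC/C(C)=C/CO[Si](c1ccccc1)(c1ccccc1)C(C)(C)C)N1[C@@H](c2ccccc2)COC1=O
F8 | step 7 | (4S)-3-{(3R,6E)-8-[(tert-butyldiphenylsilyl)oxy]-3-(hexa-1,5-dien-2-yl)-6-methyloct-6-enoyl}-4-phenyl-1,3-oxazolidin-2-one | O=C(C[C@H](C(=C)CCC=C)CC/C(C)=C/CO[Si](c1ccccc1)(c1ccccc1)C(C)(C)C)N1[C@@H](c2ccccc2)COC1=O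
F9 | step 13 | methyl (4aS,5S,8aS)-5-{(3E)-5-[(tert-butyldiphenylsilyl)oxy]-3-methylpent-3-en-1-yl}-4-hydroxy-4a-methyl-6-methylidenedecahydronaphthalene-1-carboxylate (carbinol and C1 epimers) | C=C1CC[C@@H]2[C@](C)(C(O)CCC2C(=O)OC)[C@H]1CC/C(C)=C/CO[Si](c1ccccc1)(c1ccccc1)C(C)(C)C
F10 | step 13 | methyl (4aS,5S,8aS)-5-{(3E)-5-[(tert-butyldiphenylsilyl)oxy]-3-methylpent-3-en-1-yl}-4a-methyl-6-methylidene-4-{[(methylsulfanyl)carbonothioyl]oxy}decahydronaphthalene-1-carboxylate | C=C1CC[C@@H]2[C@](C)(C(OC(=S)SC)CCC2C(=O)OC)[C@H]1CC/C(C)=C/CO[Si](c1ccccc1)(c1ccccc1)C(C)(C)C
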